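**Retrosynthetic overview**
- Last step: O-sulfation of the free phenol, placed at the end because the aryl sulfate is acid-labile.
- Key disconnection: the imidazole is cut at N3–C4 and N1–C2, giving formamidine (the N–C–N unit) and an N-Boc α-amino ketone whose carbamate nitrogen becomes N1.
- The α-amino ketone comes from the Weinreb amide of Boc-L-tyrosine and 4-methoxybenzylmagnesium chloride; the C5–N1 bond is bought with tyrosine.
- Ring order: both benzene rings are purchased; the imidazole is the only ring made (step 3).

Assumption: the target is achiral (no stereocentre, and the two imidazole N–H tautomers are one compound), so no enantiocontrol is needed; the (S) centre carried from L-tyrosine is erased on aromatisation. Compounds are numbered in the order of the forward route.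

**Step 1**
Reactants: 1 N-(tert-butoxycarbonyl)-L-tyrosine (Boc-L-Tyr-OH, free phenol); 2 N,O-dimethylhydroxylamine hydrochloride
Product: 3 tert-butyl N-[(2S)-3-(4-hydroxyphenyl)-1-[methoxy(methyl)amino]-1-oxopropan-2-yl]carbamate
Conditions: EDC·HCl (1.2 equiv), HOBt (1.1 equiv), N-methylmorpholine (2.5 equiv), CH2Cl2/DMF 9:1, 0 °C → 25 °C, 12 h
Reagents that add atoms: none
Why: Carbodiimide/HOBt amide coupling (Weinreb amide formation), in which the OBt ester is aminolysed by the hydroxylamine far faster than it acylates the free phenol, and the Boc group and the (S) centre of L-tyrosine are untouched.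

**Step 2**
Reactants: 3 Weinreb amide; 4 4-methoxybenzylmagnesium chloride (commercial 0.25 M solution in THF)
Product: 6 tert-butyl N-[(2S)-1-(4-hydroxyphenyl)-4-(4-methoxyphenyl)-3-oxobutan-2-yl]carbamate, via tris(chloromagnesium) hemiaminal 5 (not isolated)
Conditions: 4 (3.5 equiv), THF, −20 → 0 °C, 2 h; then 1 M aq. HCl, 0 °C
Reagents that add atoms: none
Why: Weinreb ketone synthesis, in which two equivalents of 4 deprotonate ArOH and NHBoc and the third adds to the amide to give the chelated tetrahedral adduct 5, which cannot over-add and collapses to ketone 6 only on the cold acidic quench that Boc survives; no stereocentre is created that persists.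

**Step 3**
Reactants: 6 N-Boc α-amino ketone; 7 formamidine acetate
Product: 10 4-{[5-(4-methoxybenzyl)-1H-imidazol-4-yl]methyl}phenol, via formimidoyl ketimine 8 (not isolated), via N-Boc imidazole 9 (not isolated)
Conditions: 7 (4 equiv), 2-methylbutan-2-ol, sealed tube, 110 °C, 16 h
Reagents that add atoms: none
Why: Proposed new method: a deprotection-free, carbamate-participating [3+2] annulation in which formamidine condenses with the ketone to the N-formimidoyl ketimine 8, whose ene-diamine tautomer holds the Boc–NH next to the protonated amidine carbon, so that 5-exo attack of the carbamate nitrogen and loss of NH3 aromatise to N-Boc imidazole 9 (forming the N3–C4 and N1–C2 bonds and the ring), and 9, being an N-acyl imidazole, passes its Boc group to the NH3 just released (giving tert-butyl carbamate) to leave 10; the self-condensing free α-amino ketone is never formed, the phenol needs no protection and the (S) centre becomes sp2; the closest known reaction types are the Bredereck imidazole synthesis from free α-amino ketone salts with formamidine or formamide and the Davidson cyclisation of α-acylamino ketones with ammonium acetate, neither of which, to my knowledge, uses a carbamate nitrogen as ring nitrogen with traceless loss of the carbamate.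

**Step 4**
Reactants: 10 phenol–imidazole
Product: 11 4-{[5-(4-methoxybenzyl)-1H-imidazol-4-yl]methyl}phenyl hydrogen sulfate (Melanocin F)
Conditions: SO3·pyridine (3 equiv), pyridine, 25 °C, 12 h; then H2O, 25 °C, 1 h; C18 chromatography (H2O/MeCN)
Reagents that add atoms: sulfur trioxide pyridine complex, [O-]S(=O)(=O)[n+]1ccccc1
Why: O-sulfation of a phenol with an SO3–amine complex, in which any imidazole N-sulfonate is hydrolysed in the aqueous hold, the anisole ring is not C-sulfonated at 25 °C, and the product is isolated as its stable imidazolium sulfate inner salt.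

**Compound list**
1 | N-(tert-butoxycarbonyl)-L-tyrosine | CC(C)(C)OC(=O)N[C@@H](Cc1ccc(O)cc1)C(=O)O | starting material
2 | N,O-dimethylhydroxylamine hydrochloride | CNOC.Cl | starting material
3 | tert-butyl N-[(2S)-3-(4-hydroxyphenyl)-1-[methoxy(methyl)amino]-1-oxopropan-2-yl]carbamate | CC(C)(C)OC(=O)N[C@@H](Cc1ccc(O)cc1)C(=O)N(C)OC | intermediate
4 | 4-methoxybenzylmagnesium chloride | COc1ccc(C[Mg]Cl)cc1 | starting material
5 | tris(chloromagnesium) salt of the tetrahedral N-methoxy-N-methyl hemiaminal adduct (phenoxide, carbamate N-magnesiated, hemiaminal alkoxide; both epimers at the hemiaminal carbon) | CC(C)(C)OC(=O)N([Mg]Cl)[C@@H](Cc1ccc(O[Mg]Cl)cc1)C(O[Mg]Cl)(Cc1ccc(OC)cc1)N(C)OC | intermediate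
6 | tert-butyl N-[(2S)-1-(4-hydroxyphenyl)-4-(4-methoxyphenyl)-3-oxobutan-2-yl]carbamate | CC(C)(C)OC(=O)N[C@@H](Cc1ccc(O)cc1)C(=O)Cc1ccc(OC)cc1 | intermediate
7 | formamidine acetate | NC=N.CC(=O)O | starting material
8 | tert-butyl N-[(2S)-1-(4-hydroxyphenyl)-3-[(iminomethyl)imino]-4-(4-methoxyphenyl)butan-2-yl]carbamate (N-formimidoyl ketimine, C=N geometry undefined, in equilibrium with its ene-diamine tautomer) | CC(C)(C)OC(=O)N[C@@H](Cc1ccc(O)cc1)C(Cc1ccc(OC)cc1)=NC=N | intermediate
9 | tert-butyl 5-(4-hydroxybenzyl)-4-(4-methoxybenzyl)-1H-imidazole-1-carboxylate | CC(C)(C)OC(=O)n1cnc(Cc2ccc(OC)cc2)c1Cc1ccc(O)cc1 | intermediate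
10 | 4-{[5-(4-methoxybenzyl)-1H-imidazol-4-yl]methyl}phenol | COc1ccc(Cc2[nH]cnc2Cc2ccc(O)cc2)cc1 | intermediate
11 | 4-{[5-(4-methoxybenzyl)-1H-imidazol-4-yl]methyl}phenyl hydrogen sulfate (Melanocin F, achiral) | COc1ccc(Cc2[nH]cnc2Cc2ccc(OS(=O)(=O)O)cc2)cc1 | target

**Total step count:** 4
**Longest linear sequence:** 4 steps (1 → 3 → 6 → 10 → 11)

**Steps most likely to fail**

Step 3 (the proposed new annulation). Risks are that the carbamate nitrogen fails to close onto the amidine, or that attack on the Boc carbonyl gives an imidazol-2-one. The fallback is the known two-stage Bredereck sequence, setting out from 6 and returning at 10. Boc is removed with 4 M HCl in 1,4-dioxane at 25 °C to give (3S)-3-amino-4-(4-hydroxyphenyl)-1-(4-methoxyphenyl)butan-2-one hydrochloride F2, kept as the salt to prevent dihydropyrazine formation. F2 is then condensed with formamidine acetate in liquid NH3 (sealed vessel, 25 °C) to give 10.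

Step 2 (Grignard addition to the unprotected, triply deprotonated substrate). Risks are poor solubility of the polymagnesium salts, enolisation, and waste of the dilute reagent. The fallback replaces organomagnesium addition by a Fukuyama thioester–organozinc coupling, setting out from 1 and returning at 6. Compound 1 is esterified with ethanethiol (EDC·HCl, catalytic DMAP, CH2Cl2, 0 °C) to S-ethyl (2S)-2-[(tert-butoxycarbonyl)amino]-3-(4-hydroxyphenyl)propanethioate F1. F1 is coupled with 4-methoxybenzylzinc chloride (3 equiv, added slowly) under PdCl2(PPh3)2 (5 mol %) in THF/toluene at 25 °C to give ketone 6 under non-basic conditions.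

Step 4 (sulfation and isolation of a zwitterion beside a nucleophilic imidazole). Risks are incomplete O-sulfation, persistent N-sulfonation, and loss on reversed-phase purification. The fallback is a masked-sulfate route, setting out from 10 and returning at 11. The phenoxide of 10 is formed selectively with NaH (1.0 equiv, THF, 0 °C) and treated with 2,2,2-trichloroethyl chlorosulfate (1.05 equiv) to give the neutral, silica-stable diester 4-{[5-(4-methoxybenzyl)-1H-imidazol-4-yl]methyl}phenyl 2,2,2-trichloroethyl sulfate F3. After normal chromatography, F3 is unmasked with zinc dust (Zn) and ammonium formate in MeOH at 25 °C to give 11.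

**Further compounds**
F1 | step 2 | S-ethyl (2S)-2-[(tert-butoxycarbonyl)amino]-3-(4-hydroxyphenyl)propanethioate | CCSC(=O)[C@H](Cc1ccc(O)cc1)NC(=O)OC(C)(C)C
F2 | step 3 | (3S)-3-amino-4-(4-hydroxyphenyl)-1-(4-methoxyphenyl)butan-2-one hydrochloride | COc1ccc(CC(=O)[C@@H](N)Cc2ccc(O)cc2)cc1.Cl
F3 | step 4 | 4-{[5-(4-methoxybenzyl)-1H-imidazol-4-yl]methyl}phenyl 2,2,2-trichloroethyl sulfate | COc1ccc(Cc2[nH]cnc2Cc2ccc(OS(=O)(=O)OCC(Cl)(Cl)Cl)cc2)cc1
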